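I started from the easy step: the four flasks differ by temperature, so I wanted one number that turns a temperature into a fraction of the substrate charge.

the same everywhere: substrate 30 mM

|  | reagent | free catalyst | temperature | remark | time |
|---|---|---|---|---|---|
| birch | 90 mM | 1 mM | 25 °C | run made earlier |  |
| cedar | 90 mM | 2.2 mM | 75 °C | run made earlier |  |
| teal | 90.0 mM | 1.5 mM | 120 °C |  | 2.5 h |
| violet | 90.0 mM | 1.5 mM | 30 °C |  | 2.5 h |
| green | 90.0 mM | 1.5 mM | 60 °C |  | 2.5 h |
| blue | 90.0 mM | 1.5 mM | 90 °C |  | 2.5 h |

- birch (time / h: target / %): 30.0: 1.2; 60.0: 2.5; 96.0: 6.3; 120: 7.0; 144: 8.1; 240: 12.5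
- cedar (time / h: target / %): 1.50: 12.8; 2.50: 20.9; 3.00: 23.8; 5.00: 36.7; 8.00: 51.0; 12.0: 65.3; 20.0: 80.4

(readings scatter by 0.5 percentage points)

* the best flask by amount of target, in percent of the substrate charged; "all alike" if 1.5 percentage points covers them all (teal / violet / green / blue / all alike)
* amount of target at the end, in percent of the substrate charged, teal
* amount of target at the end, in percent of the substrate charged, violet
* amount of target at the end, in percent of the substrate charged, green
* amount of target at the end, in percent of the substrate charged, blue

- the numbers in the tables scatter by 0.5 percentage points (one standard deviation)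
- steps thought possible: reagent + free catalyst <-> catalyst intermediate A; substrate + catalyst intermediate A <-> catalyst intermediate B; catalyst intermediate B -> free catalyst + target; target -> over-reaction product

With reagent at 3.00 equivalents I treated the substrate as pseudo-first-order and assumed the rate follows the catalyst charge. Scaled to the catalyst of the new flasks, the last birch reading gives 8.35 × 10⁻⁴ h⁻¹ and the cedar reading at 5.00 h gives 0.0624 h⁻¹. Joined straight on a logarithmic scale between their temperatures, these give 0.00128 h⁻¹ at violet's 30 °C. That is the turning rate: the fraction of the substrate charge turned into target per hour. So I expected violet to end near 0.321%. I reckoned no figure for teal, whose temperature lies outside both runs.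

The forecast named teal as best, with 72% there, 4.8% in green, 36% in blue and 0.3% in violet, a shade below mine. It warned: “Teal is probably best, though it is the most uncertain”.

The flasks gave 63.5% in teal, 0.329% in violet, 4.98% in green and 34.5% in blue. Teal was best, but 8.5 percentage points under the forecast, and at 2.50 h it held 10.4% substrate and 26.1% over-reaction product.

    reagent + free catalyst ⇌ catalyst intermediate A (K = 14.0 M⁻¹, k = 6.20 M⁻¹ min⁻¹, Ea = 60.0 kJ mol⁻¹, ΔH = −8.00 kJ mol⁻¹)
    substrate + catalyst intermediate A ⇌ catalyst intermediate B (K = 3.50 M⁻¹, k = 17.0 M⁻¹ min⁻¹, Ea = 46.0 kJ mol⁻¹, ΔH = −24.0 kJ mol⁻¹)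
    catalyst intermediate B → free catalyst + target (k = 0.130 min⁻¹, Ea = 100 kJ mol⁻¹)
    target → over-reaction product (k = 2.80 × 10⁻⁶ min⁻¹, Ea = 129 kJ mol⁻¹)
    (constants at 60 °C)

Violet's result gives a turning rate of 0.00132 h⁻¹. The neighbour flask, violet with 75 mM of substrate, ended at 0.272% of its charge, a turning rate of 0.00109 h⁻¹, lower than violet's by a factor of 1.21. So the turning rate, a fraction of the charge, did not carry over from violet to the neighbour. Counted in mM, the neighbour made twice violet's target from 2.50 times the substrate, and at 2.50 h catalyst intermediate B stood at 27.1% of the catalyst charged in the neighbour against 13.1% in violet.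

The runs were generated by integration with constants of no real substance; the scatter is artificial.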